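**Retrosynthetic overview**
1. Ring labels: A = quinone, B = para-phenylene, C = phenol ring, D = meta-phenylene. The strategy rests on ring A. Its carbonyl carbons C1 and C4 are para, C2 (OMe) and C3 (H) lie on one flank, and the adjacent carbons C5 (O–ring D) and C6 (CH2CH2–ring B) lie on the other. This maps onto carbene carbon (C1) + 1-methoxyvinyl (C2, C3) + CO (C4) + the two carbons of an aryloxy/alkyl alkyne (C5, C6).
2. The 18-membered ring is opened at the ring C–CH2CH2–ring D bridge: saturated bridge ⇐ stilbene ⇐ ring-closing metathesis of two styrenes on the quinone. The hydrogenation also frees the benzyl-protected ring C phenol.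
3. Quinone ⇐ 4-methoxyphenol ((NH4)2Ce(NO3)6) ⇐ Dötz benzannulation of pentacarbonyl[methoxy(1-methoxyvinyl)carbene]chromium with an aryl ynol ether that carries ring D on oxygen and rings B–C on carbon.
4. The ynol ether C(sp)–O bond comes from 3-vinylphenol and a 1,1-dibromoalkene (copper catalysis, then dehydrobromination). This keeps alkyllithium reagents away from the styrenes and avoids alkylating an acetylide with an elimination-prone 2-arylethyl halide. The dibromoalkene stems from an Ullmann ether of rings B and C.
5. Order of ring formation: rings B, C and D are bought, ring A is built in step 8, and the macrocycle is closed in step 10.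

Key step: step 8

Remark on the chemistry: the target has no stereocentre. The geometry of the stilbene double bond formed by metathesis is left undefined, because both isomers give the same product on hydrogenation.

**Step 1**
Reactants: 1 4-(benzyloxy)-3-hydroxybenzaldehyde; 2 methyl 3-(4-bromophenyl)propanoate
Product: 3 methyl 3-{4-[2-(benzyloxy)-5-formylphenoxy]phenyl}propanoate
Conditions: CuI (10 mol %), N,N-dimethylglycine hydrochloride (30 mol %), Cs2CO3, 1,4-dioxane, 100 °C
Reagents that add atoms: none
Why: Ligand-accelerated Ullmann diaryl ether coupling, in which the monovalent copper phenoxide of 1 couples with the aryl bromide while aldehyde, methyl ester and benzyl ether are inert to Cs2CO3 in dry dioxane.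

**Step 2**
Reactants: 3 methyl 3-{4-[2-(benzyloxy)-5-formylphenoxy]phenyl}propanoate
Product: 4 methyl 3-{4-[2-(benzyloxy)-5-vinylphenoxy]phenyl}propanoate
Conditions: MePPh3Br (1.3 equiv), KOtBu (1.2 equiv), THF, 0 °C
Reagents that add atoms: methyltriphenylphosphonium bromide, C[P+](c1ccccc1)(c1ccccc1)c1ccccc1.[Br-]
Why: Wittig methylenation, in which the non-stabilised ylide adds to the aldehyde far faster than to the ester and the slight excess of phosphonium salt over base leaves no free alkoxide.

**Step 3**
Reactants: 4 methyl 3-{4-[2-(benzyloxy)-5-vinylphenoxy]phenyl}propanoate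
Product: 5 3-{4-[2-(benzyloxy)-5-vinylphenoxy]phenyl}propanal
Conditions: i-Bu2AlH (1.05 equiv), toluene, −78 °C; MeOH, then aq Rochelle salt
Reagents that add atoms: none
Why: Partial ester reduction with i-Bu2AlH, in which the aluminium hemiacetal persists at −78 °C and gives the aldehyde only on quench, and the styrene is not hydroaluminated at this temperature.

**Step 4**
Reactants: 5 3-{4-[2-(benzyloxy)-5-vinylphenoxy]phenyl}propanal
Product: 6 1-(benzyloxy)-2-[4-(4,4-dibromobut-3-en-1-yl)phenoxy]-4-vinylbenzene
Conditions: CBr4, PPh3, CH2Cl2, 0 °C; aq NaHCO3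
Reagents that add atoms: carbon tetrabromide, BrC(Br)(Br)Br
Why: Ramirez gem-dibromoolefination (first stage of the Corey–Fuchs sequence), a Wittig-type reaction of Ph3P=CBr2 that is reliable for unbranched aliphatic aldehydes and leaves styrene and ethers untouched.

**Step 5**
Reactants: 7 3-hydroxybenzaldehyde
Product: 8 3-vinylphenol
Conditions: MePPh3Br (2.4 equiv), KOtBu (2.3 equiv), THF, 0 °C → rt; aq NH4Cl
Reagents that add atoms: methyltriphenylphosphonium bromide, C[P+](c1ccccc1)(c1ccccc1)c1ccccc1.[Br-]
Why: Wittig methylenation with a second equivalent of ylide to absorb the phenol proton, since the phenoxide-bearing aldehyde is still electrophilic enough for a non-stabilised ylide.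

**Step 6**
Reactants: 6 1-(benzyloxy)-2-[4-(4,4-dibromobut-3-en-1-yl)phenoxy]-4-vinylbenzene; 8 3-vinylphenol
Product: 10 1-(benzyloxy)-2-{4-[4-(3-vinylphenoxy)but-3-yn-1-yl]phenoxy}-4-vinylbenzene (aryl ynol ether), via (Z)-1-bromo enol ether 9 (not isolated)
Conditions: CuI (10 mol %), 2,2'-bipyridine (20 mol %), K3PO4, toluene, BHT (trace), 110 °C; then KOtBu, 1,4-dioxane, rt; chromatography on Et3N-deactivated silica
Reagents that add atoms: none
Why: Copper-catalysed Ullmann-type vinylic C–O coupling of a 1,1-dibromoalkene with a phenol occurs at the less hindered C–Br bond trans to the alkyl chain, which places H and Br anti in 9 so that KOtBu completes an E2 dehydrobromination to the ynol ether.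

**Step 7**
Reactants: 11 methyl vinyl ether; 12 hexacarbonylchromium Cr(CO)6
Product: 15 pentacarbonyl[methoxy(1-methoxyvinyl)carbene]chromium, via 1-methoxyvinyllithium 13 (not isolated), via lithium acylchromate 14 (not isolated)
Conditions: t-BuLi, THF, −78 → 0 °C; Cr(CO)6, Et2O, 0 °C → rt; Me3OBF4, CH2Cl2, 0 °C
Reagents that add atoms: trimethyloxonium tetrafluoroborate, C[O+](C)C.F[B-](F)(F)F
Why: Fischer carbene synthesis, in which the α-lithiated enol ether adds to a CO ligand of zerovalent chromium and the resulting acylate is O-methylated by the hard Meerwein salt.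

**Step 8**
Reactants: 15 pentacarbonyl[methoxy(1-methoxyvinyl)carbene]chromium; 10 1-(benzyloxy)-2-{4-[4-(3-vinylphenoxy)but-3-yn-1-yl]phenoxy}-4-vinylbenzene
Product: 17 3-(2-{4-[2-(benzyloxy)-5-vinylphenoxy]phenyl}ethyl)-4,5-dimethoxy-2-(3-vinylphenoxy)phenol, via tricarbonylchromium arene complex 16 (not isolated)
Conditions: 15 (1.5 equiv), degassed THF, 50 °C, 10 added over 2 h, then 12 h; then air, EtOAc, rt
Reagents that add atoms: none
Why: Heating expels a cis CO ligand from the zerovalent chromium centre of 15, the alkyne of 10 takes the free site and inserts into the Cr=C bond to give a chromium-bound vinylcarbene, a CO ligand migrates onto the new carbene carbon to give a dienylketene complex, and this closes and tautomerises to the phenol, so that the bonds C1–C6, C5–C4 and C4–C3 of ring A arise in one operation. The reaction type is the Dötz benzannulation of an alkenyl Fischer carbene, the variant least diverted to five-membered rings; alkoxyalkynes have served as partners whereas aryl ynol ethers have seldom been tried, so 10 lies at the edge of the known scope rather than outside it. Ring A closes by 6π electrocyclisation of the dienylketene on the metal (ketene carbon C4 onto the CH2 terminus C3 of the methoxyvinyl group) followed by enolisation, and no stereocentre is created. The step needs one orientation of the alkyne, with the alkyl-bearing carbon bonded to carbene carbon C1 and the aryloxy-bearing carbon next to the inserted CO: the oxygen lone pair makes the alkyl-bearing carbon the nucleophilic end that seeks the electrophilic carbene carbon and leaves the aryloxy group on the new carbene carbon, which it stabilises as in a Fischer carbene, the same polarity that governs ynamine insertion into such complexes. The opposing steric preference should be weak, since a divalent oxygen and an unbranched CH2 differ little in size at the alkyne, and the orientation is to be checked on 17 by an NOE between the ring A benzylic CH2 and the C1 methoxy group. Chemoselectivity rests on the much faster uptake of alkynes than of unactivated styrenes by the unsaturated chromium centre, on the lack of a β-hydrogen on the O-aryl group (no retro-ene loss of ketene at 50 °C) and on slow addition of 10, which keeps a second ynol ether from trapping the ketene by [2+2] cycloaddition.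

**Step 9**
Reactants: 17 3-(2-{4-[2-(benzyloxy)-5-vinylphenoxy]phenyl}ethyl)-4,5-dimethoxy-2-(3-vinylphenoxy)phenol
Product: 18 3-(2-{4-[2-(benzyloxy)-5-vinylphenoxy]phenyl}ethyl)-5-methoxy-2-(3-vinylphenoxy)-1,4-benzoquinone
Conditions: (NH4)2Ce(NO3)6 (2.1 equiv), MeCN–H2O, 0 °C, short contact time
Reagents that add atoms: water, O
Why: Oxidative demethylation of a 4-methoxyphenol by tetravalent cerium (two one-electron oxidations, ipso attack of water at C1, loss of methanol), selective because the trioxygenated phenol is oxidised at a far lower potential than the styrenes, the benzyl ether or the C2 methoxy group.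

**Step 10**
Reactants: 18 3-(2-{4-[2-(benzyloxy)-5-vinylphenoxy]phenyl}ethyl)-5-methoxy-2-(3-vinylphenoxy)-1,4-benzoquinone
Product: 19 18-membered macrocyclic stilbene quinone (ring C–CH=CH–ring D, ring C phenol still benzylated, alkene geometry open)
Conditions: second-generation Grubbs catalyst (H2IMes)(PCy3)Cl2Ru=CHPh (10 mol % in portions), toluene, 1 mM, 80 °C, argon sparge
Reagents that add atoms: none
Why: Ring-closing metathesis of two terminal styrenes, driven by loss of ethylene and favoured over oligomerisation by high dilution; the trisubstituted and tetrasubstituted quinone double bonds are metathesis-inert and quinones are tolerated by ruthenium alkylidenes.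

**Step 11**
Reactants: 19 18-membered macrocyclic stilbene quinone
Product: 21 target CNP0332646.0 (macrocyclic bis(bibenzyl) methoxyquinone), via macrocyclic hydroquinone 20 (not isolated)
Conditions: H2 (1 atm), 10% Pd/C, EtOAc–THF, rt; filter; then air, silica gel, EtOAc, rt
Reagents that add atoms: none
Why: Heterogeneous catalytic hydrogenation saturates the stilbene, hydrogenolyses the aryl benzyl ether and reduces the quinone to 20, and autoxidation of this electron-rich hydroquinone in air restores the quinone while the isolated ring C phenol is not oxidised by air.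

**Compound list**
1 | 4-(benzyloxy)-3-hydroxybenzaldehyde | O=Cc1ccc(OCc2ccccc2)c(O)c1 | starting material
2 | methyl 3-(4-bromophenyl)propanoate | COC(=O)CCc1ccc(Br)cc1 | starting material
3 | methyl 3-{4-[2-(benzyloxy)-5-formylphenoxy]phenyl}propanoate | COC(=O)CCc1ccc(Oc2cc(C=O)ccc2OCc3ccccc3)cc1 | intermediate
4 | methyl 3-{4-[2-(benzyloxy)-5-vinylphenoxy]phenyl}propanoate | COC(=O)CCc1ccc(Oc2cc(C=C)ccc2OCc3ccccc3)cc1 | intermediate
5 | 3-{4-[2-(benzyloxy)-5-vinylphenoxy]phenyl}propanal | O=CCCc1ccc(Oc2cc(C=C)ccc2OCc3ccccc3)cc1 | intermediate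
6 | 1-(benzyloxy)-2-[4-(4,4-dibromobut-3-en-1-yl)phenoxy]-4-vinylbenzene | BrC(Br)=CCCc1ccc(Oc2cc(C=C)ccc2OCc3ccccc3)cc1 | intermediate
7 | 3-hydroxybenzaldehyde | O=Cc1cccc(O)c1 | starting material
8 | 3-vinylphenol | C=Cc1cccc(O)c1 | intermediate
9 | 1-(benzyloxy)-2-{4-[(3Z)-4-bromo-4-(3-vinylphenoxy)but-3-en-1-yl]phenoxy}-4-vinylbenzene | Br/C(Oc1cccc(C=C)c1)=C\CCc1ccc(Oc2cc(C=C)ccc2OCc3ccccc3)cc1 | intermediate
10 | 1-(benzyloxy)-2-{4-[4-(3-vinylphenoxy)but-3-yn-1-yl]phenoxy}-4-vinylbenzene | C=Cc1cccc(OC#CCCc2ccc(Oc3cc(C=C)ccc3OCc4ccccc4)cc2)c1 | intermediate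
11 | methyl vinyl ether | COC=C | starting material
12 | hexacarbonylchromium Cr(CO)6 | O=C=[Cr](=C=O)(=C=O)(=C=O)(=C=O)=C=O | starting material
13 | 1-methoxyvinyllithium | [Li]C(=C)OC | intermediate
14 | lithium pentacarbonyl(2-methoxyacryloyl)chromate | [Li+].[O-]C(=[Cr](=C=O)(=C=O)(=C=O)(=C=O)=C=O)C(=C)OC | intermediate
15 | pentacarbonyl[methoxy(1-methoxyvinyl)carbene]chromium | COC(=[Cr](=C=O)(=C=O)(=C=O)(=C=O)=C=O)C(=C)OC | intermediate
16 | tricarbonylchromium complex of 17, bound η6 to ring A (written as two parts) | COc1cc(O)c(Oc2cccc(C=C)c2)c(CCc2ccc(Oc3cc(C=C)ccc3OCc4ccccc4)cc2)c1OC.O=C=[Cr](=C=O)=C=O | intermediate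
17 | 3-(2-{4-[2-(benzyloxy)-5-vinylphenoxy]phenyl}ethyl)-4,5-dimethoxy-2-(3-vinylphenoxy)phenol | COc1cc(O)c(Oc2cccc(C=C)c2)c(CCc2ccc(Oc3cc(C=C)ccc3OCc4ccccc4)cc2)c1OC | intermediate
18 | 3-(2-{4-[2-(benzyloxy)-5-vinylphenoxy]phenyl}ethyl)-5-methoxy-2-(3-vinylphenoxy)-1,4-benzoquinone | COC1=CC(=O)C(Oc2cccc(C=C)c2)=C(CCc2ccc(Oc3cc(C=C)ccc3OCc4ccccc4)cc2)C1=O | intermediate
19 | macrocyclic stilbene quinone, O-benzylated (alkene geometry open) | COC1=CC(=O)C2=C(CCc3ccc(cc3)Oc4cc(ccc4OCc5ccccc5)C=Cc6cccc(c6)O2)C1=O | intermediate
20 | macrocyclic hydroquinone | COc1cc(O)c2c(CCc3ccc(cc3)Oc4cc(ccc4O)CCc5cccc(c5)O2)c1O | intermediate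
21 | CNP0332646.0 | COC1=CC(=O)C2=C(CCc3ccc(cc3)Oc3cc(ccc3O)CCc3cccc(c3)O2)C1=O | target

**Step count**
Total steps: 11. Longest linear sequence: 9 (steps 1, 2, 3, 4, 6, 8, 9, 10, 11).

**Steps most likely to fail**

**Step 8.** Three processes could defeat the step:
- The alkyne may insert in the opposite orientation.
- A second ynol ether may intercept the ketene.
- The carbene complex may decay before insertion.

The fallback sets out from bromo enol ether 9, isolated by leaving out KOtBu in step 6, and comes back at quinone 18. The partners exchange roles: the alkenyl carbene carries the ring D oxygen (C5) and the ring B side chain (C6), and a small alkyne supplies C2 and C3.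
- Bromine–lithium exchange of 9 (t-BuLi, Et2O–THF, −95 °C) is much faster than addition to a styrene. Addition to Cr(CO)6 and methylation with Me3OBF4 should then give the α-aryloxyalkenyl carbene complex F1.
- F1 is heated in THF with methoxyacetylene F2, freshly made from chloroacetaldehyde dimethyl acetal and NaNH2 in liquid NH3.
- For this terminal alkyne the steric and polar preferences coincide. The CH end binds the carbene carbon (now C4) and the methoxy-bearing carbon ends next to the CO-derived C1, which gives the isomeric 4-methoxyphenol F3.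
- (NH4)2Ce(NO3)6 converts F3 into 18, because the quinone no longer records which carbonyl came from the carbene.

**Step 10.** Intermolecular metathesis to oligomers may outrun closure of the 18-membered ring, or the catalyst may die before two sluggish styrenes are joined. The fallback sets out from phenol 17 and comes back at 19, replacing metathesis by a reductive carbonyl coupling at the arene stage.
- Silylation (TBSCl, imidazole, DMF) gives the silyl ether F4.
- Lemieux–Johnson cleavage (OsO4 cat., NaIO4, 2,6-lutidine, dioxane–H2O) of both vinyl groups gives the dialdehyde F5.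
- McMurry coupling with low-valent titanium (TiCl4, Zn, pyridine, THF, reflux, syringe-pump addition) gives the macrocyclic stilbene silyl ether F6.
- Bu4NF frees the macrocyclic stilbene phenol F7, and (NH4)2Ce(NO3)6 oxidises it to 19.

**Step 6.** Oxidative addition of the alkyl-substituted dibromoalkene may be slow, a second substitution may lead to a ketene acetal, or the styrenes may polymerise at 110 °C. The fallback sets out from ester 4 and phenol 8 and comes back at ynol ether 10. It builds the triple bond by elimination from a ketone derivative at low temperature.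
- Chloromethyllithium, generated in the presence of 4 from ICH2Cl and MeLi·LiBr at −78 °C, should give the chloromethyl ketone F8.
- Williamson etherification with 8 (K2CO3, NaI, acetone) gives the aryloxymethyl ketone F9.
- LiN(SiMe3)2 removes the more acidic proton next to the aryloxy group, and PhNTf2 traps the chelated enolate as the (Z)-enol triflate F10.
- KOtBu (THF, −78 °C) effects anti elimination of triflate to give 10.

**Further compounds**
F1 | step 8 | pentacarbonyl{methoxy[(1E)-1-(3-vinylphenoxy)-4-{4-[2-(benzyloxy)-5-vinylphenoxy]phenyl}but-1-en-1-yl]carbene}chromium | COC(=[Cr](=C=O)(=C=O)(=C=O)(=C=O)=C=O)/C(Oc1cccc(C=C)c1)=C\CCc1ccc(Oc2cc(C=C)ccc2OCc3ccccc3)cc1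
F2 | step 8 | methoxyacetylene | COC#C
F3 | step 8 | 2-(2-{4-[2-(benzyloxy)-5-vinylphenoxy]phenyl}ethyl)-4,6-dimethoxy-3-(3-vinylphenoxy)phenol | COc1cc(OC)c(Oc2cccc(C=C)c2)c(CCc2ccc(Oc3cc(C=C)ccc3OCc4ccccc4)cc2)c1O
F4 | step 10 | tert-butyldimethylsilyl ether of 17 | COc1cc(O[Si](C)(C)C(C)(C)C)c(Oc2cccc(C=C)c2)c(CCc2ccc(Oc3cc(C=C)ccc3OCc4ccccc4)cc2)c1OC
F5 | step 10 | dialdehyde (both vinyl groups of F4 cleaved to formyl) | COc1cc(O[Si](C)(C)C(C)(C)C)c(Oc2cccc(C=O)c2)c(CCc2ccc(Oc3cc(C=O)ccc3OCc4ccccc4)cc2)c1OC
F6 | step 10 | macrocyclic stilbene silyl ether (alkene geometry open) | COc1cc(O[Si](C)(C)C(C)(C)C)c2c(CCc3ccc(cc3)Oc4cc(ccc4OCc5ccccc5)C=Cc6cccc(c6)O2)c1OC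
F7 | step 10 | macrocyclic stilbene 4-methoxyphenol (alkene geometry open) | COc1cc(O)c2c(CCc3ccc(cc3)Oc4cc(ccc4OCc5ccccc5)C=Cc6cccc(c6)O2)c1OC
F8 | step 6 | 4-{4-[2-(benzyloxy)-5-vinylphenoxy]phenyl}-1-chlorobutan-2-one | ClCC(=O)CCc1ccc(Oc2cc(C=C)ccc2OCc3ccccc3)cc1
F9 | step 6 | 4-{4-[2-(benzyloxy)-5-vinylphenoxy]phenyl}-1-(3-vinylphenoxy)butan-2-one | C=Cc1cccc(OCC(=O)CCc2ccc(Oc3cc(C=C)ccc3OCc4ccccc4)cc2)c1
F10 | step 6 | (1Z)-4-{4-[2-(benzyloxy)-5-vinylphenoxy]phenyl}-1-(3-vinylphenoxy)but-1-en-2-yl triflate | C=Cc1cccc(O/C=C(\OS(=O)(=O)C(F)(F)F)CCc2ccc(Oc3cc(C=C)ccc3OCc4ccccc4)cc2)c1
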